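**Retrosynthetic overview**

1. The (S)-lactol is released last, by neutral lipase deacylation of an (S)-acylal. The acylal comes from an acylative dynamic kinetic resolution of the racemic 3-hydroxyphthalide.
2. The seven-membered depsidone ring is closed by palladium carbonylative lactonisation (ring-A C–Br + CO + ring-B phenol).
3. Ring B is made by an anionic Michael–Claisen benzannulation. The feature it rests on: the ring-B carbon bearing the lactone carbonyl, the ring-B carbon bearing the lactol carbon, and those two exocyclic carbons with the ring oxygen are C-3, C-4, C-2, C-5 and O-1 of a 4-bromo-5-alkoxybutenolide. The other four ring-B carbons (diaryl-ether carbon, ester-oxygen carbon, hydroxymethyl carbon, phenol carbon) are C-4 to C-1 of a 4-aryloxy-2-(silyloxymethyl)acetoacetate enol silyl ether.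
4. The donor comes from a crossed Claisen of methyl 3-silyloxypropanoate with the ring-A aryloxyacetyl imidazolide. Ring A comes from atranol (acetonide, ortho-bromination, O-alkylation). The acceptor comes from 4-bromofurfural by photooxygenation.
5. Ring order: ring A (bought) → ring B with its fused acetal-lactone (key step) → central seven-membered ring → lactol stereocentre.

Key step: step 10

Assumption: the free lactol carbon of a 3-hydroxyphthalide epimerises by ring-chain tautomerism in acid or base, so S is fixed as an acylal and the hydroxyl is released only in the last, neutral step; the isothiourea enantiomer that gives S is taken to be identified in a trial run, both enantiomers being available.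

Notation: Ar = 6-bromo-2,2,7-trimethyl-4H-1,3-benzodioxin-5-yl (ring A, with its phenol and hydroxymethyl group tied as an acetonide).

**Step 1**
Reactants: 1 4-bromofuran-2-carbaldehyde
Product: 2 4-bromo-5-hydroxyfuran-2(5H)-one (racemic)
Conditions: O2, rose bengal (cat.), hν (visible), MeOH, 0 °C
Reagents that add atoms: oxygen, O=O
Why: Dye-sensitised singlet-oxygen [4+2] photooxygenation of the furan and methanolysis of the endoperoxide should expel the formyl carbon as methyl formate, so the formyl-bearing furan carbon becomes the lactone carbonyl and the bromine sits on C-4 next to the lactol carbon by construction, with no regiochemical question of the kind a mono-debromination of a 3,4-dibromobutenolide would raise.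

**Step 2**
Reactants: 2 4-bromo-5-hydroxyfuran-2(5H)-one
Product: 3 5-(benzyloxy)-4-bromofuran-2(5H)-one (racemic)
Conditions: BnOH, TsOH (cat.), toluene, reflux, Dean–Stark
Reagents that add atoms: benzyl alcohol, OCc1ccccc1
Why: Acid-catalysed pseudo-ester formation (acetalisation of the γ-hydroxybutenolide with azeotropic removal of water) should give the benzyl acetal, chosen because it can later be removed by neutral hydrogenolysis in the presence of silyl ethers and an acetonide.

**Step 3**
Reactants: 4 atranol (2,6-dihydroxy-4-methylbenzaldehyde)
Product: 5 2-(hydroxymethyl)-5-methylbenzene-1,3-diol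
Conditions: NaBH4, THF/MeOH, 0 °C; aq. NH4Cl
Reagents that add atoms: none
Why: Borohydride reduction of the aryl aldehyde to the benzylic alcohol, kept cold and short so that no further reduction through a quinone methide sets in; the triol should be used without storage.

**Step 4**
Reactants: 5 2-(hydroxymethyl)-5-methylbenzene-1,3-diol
Product: 6 2,2,7-trimethyl-4H-1,3-benzodioxin-5-ol
Conditions: Me2C(OMe)2, PPTS (cat.), acetone, rt
Reagents that add atoms: 2,2-dimethoxypropane, COC(C)(C)OC
Why: Acid-catalysed transacetalisation should close the six-membered benzodioxine on the benzylic hydroxyl and one of the two equivalent phenols, which protects the salicyl alcohol and leaves exactly one phenol free without any selectivity issue.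

**Step 5**
Reactants: 6 2,2,7-trimethyl-4H-1,3-benzodioxin-5-ol
Product: 7 6-bromo-2,2,7-trimethyl-4H-1,3-benzodioxin-5-ol
Conditions: NBS, i-Pr2NH (cat.), CH2Cl2, −20 → 0 °C
Reagents that add atoms: N-bromosuccinimide, O=C1CCC(=O)N1Br
Why: Amine-mediated ortho-selective electrophilic bromination of a phenol should deliver bromine to the only free ortho position, which is also para to the acetal oxygen.

**Step 6**
Reactants: 7 6-bromo-2,2,7-trimethyl-4H-1,3-benzodioxin-5-ol; 8 methyl bromoacetate
Product: 10 (aryloxy)acetic acid ArOCH2CO2H, via methyl aryloxyacetate 9 (not isolated)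
Conditions: K2CO3, DMF, rt; then LiOH, THF/H2O, rt; aq. HCl to pH 4, 0 °C
Reagents that add atoms: lithium hydroxide, [Li+].[OH-]
Why: Williamson ether synthesis on the phenoxide followed by saponification in the same flask; the acetonide tolerates both bases and the brief cold acidification.

**Step 7**
Reactants: 11 methyl 3-hydroxypropanoate
Product: 12 methyl 3-[(tert-butyldimethylsilyl)oxy]propanoate
Conditions: TBSCl, imidazole, CH2Cl2, rt
Reagents that add atoms: tert-butyldimethylsilyl chloride, CC(C)(C)[Si](C)(C)Cl
Why: Standard silylation of a primary alcohol.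

**Step 8**
Reactants: 10 (aryloxy)acetic acid; 12 methyl 3-[(tert-butyldimethylsilyl)oxy]propanoate
Product: 15 methyl 4-(aryloxy)-2-{[(tert-butyldimethylsilyl)oxy]methyl}-3-oxobutanoate (racemic at C-2), via acyl imidazolide 13 (not isolated), via lithium ester enolate 14 (not isolated)
Conditions: 10, CDI, THF, rt; 12, LDA (2.2 equiv each), THF, −78 °C; combine at −78 °C; AcOH
Reagents that add atoms: none
Why: Crossed Claisen condensation, in which the lithium enolate of the β-silyloxy ester is C-acylated by the acyl imidazolide at −78 °C, where β-elimination of silanolate is slow; this places the protected hydroxymethyl group on C-2 directly and avoids a mono-hydroxymethylation of an acetoacetate, and the second equivalent of enolate takes up the acidic proton of the product.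

**Step 9**
Reactants: 15 methyl 4-(aryloxy)-2-{[(tert-butyldimethylsilyl)oxy]methyl}-3-oxobutanoate
Product: 16 methyl (Z)-4-(aryloxy)-2-{[(tert-butyldimethylsilyl)oxy]methyl}-3-[(triethylsilyl)oxy]but-2-enoate
Conditions: TESOTf, Et3N, CH2Cl2, −78 → 0 °C
Reagents that add atoms: triethylsilyl triflate, CC[Si](CC)(CC)OS(=O)(=O)C(F)(F)F
Why: Soft enolisation and O-silylation of the β-keto ester with silyl triflate and amine should give the β-silyloxy acrylate, drawn as the Z isomer; any E isomer is carried along because both give the same dienolate.

**Step 10**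
Reactants: 16 methyl (Z)-4-(aryloxy)-2-{[(tert-butyldimethylsilyl)oxy]methyl}-3-[(triethylsilyl)oxy]but-2-enoate; 3 5-(benzyloxy)-4-bromofuran-2(5H)-one
Product: 19 4-(aryloxy)-3-(benzyloxy)-6-{[(tert-butyldimethylsilyl)oxy]methyl}-7-hydroxy-5-[(triethylsilyl)oxy]isobenzofuran-1(3H)-one (racemic), via lithium dienolate 17 (not isolated), via 4-alkylated butenolide 18 (not isolated)
Conditions: LDA (1.05 equiv), THF, −78 °C; added to 3, THF, −78 °C; then LiHMDS (1.5 equiv), −78 → −10 °C; AcOH
Reagents that add atoms: none
Why: Proposed new method: LDA should remove a proton from the aryloxy-bearing γ-CH2 of 16 to give dienolate 17, whose γ-carbon adds to C-4 of butenolide 3 and expels bromide (addition–elimination) to give 18; LiHMDS then removes the remaining, now doubly vinylogous proton, the lactone α-carbon of the extended enolate attacks the methyl ester, methoxide leaves and the cyclohexadienone tautomerises to the phenol, the bromide having supplied the oxidation level so that no oxidant is needed. The closest known reaction types are Michael–Claisen anionic benzannulations of the Staunton–Weinreb kind and carbon-nucleophile substitution at C-4 of 4-halobutenolides; new here are the acyclic β-silyloxyacrylate γ-anion as four-carbon partner and aromatisation by halide loss. Ring B is closed by a 6-exo-trig Claisen (Dieckmann-type) acyl substitution, and the five-membered acetal-lactone is carried in intact. No stereocentre is formed; the acetal carbon stays racemic and keeps its hydrogen. The step needs γ- over α-attack of the dienolate, secured by the fully substituted α-carbon and by the irreversible bromide loss from the γ-adduct, and it needs conjugate addition over deprotonation of the acetal C–H, secured by inverse addition of one equivalent of dienolate at −78 °C before any second base is present. The enol-ether geometry of 16 does not matter, because rotation about the Cα–Cβ bond in the anions lets the ester reach the lactone α-carbon.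

**Step 11**
Reactants: 19 the ring-B phthalide with 5-OTES
Product: 20 4-(aryloxy)-3-(benzyloxy)-6-{[(tert-butyldimethylsilyl)oxy]methyl}-5,7-dihydroxyisobenzofuran-1(3H)-one (racemic)
Conditions: TBAF, AcOH, THF, −20 → 0 °C
Reagents that add atoms: none
Why: Buffered fluoride desilylation should cleave the aryl triethylsilyl ether much faster than the primary alkyl TBS ether, and the acetic acid keeps a free phenoxide from opening the pseudo-ester.

**Step 12**
Reactants: 20 the 5,7-dihydroxyphthalide aryl bromide
Product: 21 depsidone (racemic): seven-membered aryl ester between the new ring-A carbonyl carbon and ring-B O-5; ring A keeps the acetonide and methyl group; ring B keeps CH2OTBS, the free phenol next to the phthalide carbonyl and the 3-benzyloxyphthalide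
Conditions: Pd(OAc)2, Xantphos, CO (1 atm), Et3N, toluene, 100 °C, 0.01 M
Reagents that add atoms: carbon monoxide, [C-]#[O+]
Why: Palladium-catalysed carbonylative lactonisation (oxidative addition into the aryl bromide, CO insertion, capture of the acylpalladium by the neighbouring phenol) should close the seven-membered ring, since the other phenol is hydrogen-bonded to the phthalide carbonyl and cannot reach the acyl group within the molecule.

**Step 13**
Reactants: 21 depsidone with one free phenol
Product: 22 depsidone 21 with the ring-B phenol as its TBS ether (racemic)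
Conditions: TBSOTf, 2,6-lutidine, CH2Cl2, 0 °C
Reagents that add atoms: tert-butyldimethylsilyl triflate, CC(C)(C)[Si](C)(C)OS(=O)(=O)C(F)(F)F
Why: Silylation with silyl triflate and lutidine caps the only remaining hydroxyl, so that the later acylation can touch nothing but the lactol.

**Step 14**
Reactants: 22 fully protected benzyl acetal
Product: 23 racemic lactol (3-hydroxyphthalide) of the protected depsidone
Conditions: H2 (1 atm), Pd/C, EtOAc, rt
Reagents that add atoms: none
Why: Hydrogenolysis of the O-benzyl acetal should free the lactol under neutral conditions that leave the silyl ethers, the acetonide and both lactones untouched; the bromide is gone by this point, so nothing else is reducible.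

**Step 15**
Reactants: 23 racemic lactol
Product: 24 (S)-lactol isobutyrate (acylal) of the protected depsidone
Conditions: (i-PrCO)2O, HyperBTM (5 mol %, enantiomer giving the S ester), i-Pr2NEt, CHCl3, 0 °C
Reagents that add atoms: isobutyric anhydride, CC(C)C(=O)OC(=O)C(C)C
Why: Isothiourea-catalysed acylative dynamic kinetic resolution of a 3-hydroxyphthalide, in which the base keeps the lactol enantiomers in equilibrium through the ring-opened formyl carboxylate while the chiral acyl isothiouronium acylates one of them, so the lactol carbon is set as S by catalyst control.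

**Step 16**
Reactants: 24 (S)-lactol isobutyrate, protected
Product: 25 (S)-lactol isobutyrate with both phenols and both hydroxymethyl groups free
Conditions: 48% aq. HF, MeCN, 0 °C → rt
Reagents that add atoms: none
Why: Aqueous HF should cleave both TBS ethers and hydrolyse the phenolic acetonide in one operation, while the acylal is not ionised under these conditions, so no bond to the stereocentre is broken.

**Step 17**
Reactants: 25 (S)-lactol isobutyrate, deprotected
Product: 26 target, (S)-lactol (CNP0155661.1)
Conditions: Candida antarctica lipase B (immobilised), n-BuOH, 2-MeTHF, 30 °C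
Reagents that add atoms: none
Why: Lipase-catalysed alcoholysis cleaves the acyl C–O bond in a neutral, non-aqueous medium, so the S configuration is retained and the released lactol meets neither acid nor base; the product should be isolated cold by filtration and evaporation.

**Compound list**

1 | 4-bromofuran-2-carbaldehyde | O=Cc1cc(Br)co1 | starting material
2 | 4-bromo-5-hydroxyfuran-2(5H)-one (racemic) | OC1OC(=O)C=C1Br | intermediate
3 | 5-(benzyloxy)-4-bromofuran-2(5H)-one (racemic) | O=C1C=C(Br)C(OCc2ccccc2)O1 | intermediate
4 | atranol, 2,6-dihydroxy-4-methylbenzaldehyde | Cc1cc(O)c(C=O)c(O)c1 | starting material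
5 | 2-(hydroxymethyl)-5-methylbenzene-1,3-diol | Cc1cc(O)c(CO)c(O)c1 | intermediate
6 | 2,2,7-trimethyl-4H-1,3-benzodioxin-5-ol | CC1(C)OCc2c(O)cc(C)cc2O1 | intermediate
7 | 6-bromo-2,2,7-trimethyl-4H-1,3-benzodioxin-5-ol | CC1(C)OCc2c(O)c(Br)c(C)cc2O1 | intermediate
8 | methyl bromoacetate | COC(=O)CBr | starting material
9 | methyl [(6-bromo-2,2,7-trimethyl-4H-1,3-benzodioxin-5-yl)oxy]acetate | COC(=O)COc1c(Br)c(C)cc2OC(C)(C)OCc12 | intermediate
10 | [(6-bromo-2,2,7-trimethyl-4H-1,3-benzodioxin-5-yl)oxy]acetic acid | OC(=O)COc1c(Br)c(C)cc2OC(C)(C)OCc12 | intermediate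
11 | methyl 3-hydroxypropanoate | COC(=O)CCO | starting material
12 | methyl 3-[(tert-butyldimethylsilyl)oxy]propanoate | COC(=O)CCO[Si](C)(C)C(C)(C)C | intermediate
13 | 1-[(aryloxy)acetyl]imidazole | O=C(COc1c(Br)c(C)cc2OC(C)(C)OCc12)n1ccnc1 | intermediate
14 | lithium enolate of 12 | COC(O[Li])=CCO[Si](C)(C)C(C)(C)C | intermediate
15 | methyl 4-(aryloxy)-2-{[(tert-butyldimethylsilyl)oxy]methyl}-3-oxobutanoate (racemic) | COC(=O)C(CO[Si](C)(C)C(C)(C)C)C(=O)COc1c(Br)c(C)cc2OC(C)(C)OCc12 | intermediate
16 | methyl (Z)-4-(aryloxy)-2-{[(tert-butyldimethylsilyl)oxy]methyl}-3-[(triethylsilyl)oxy]but-2-enoate | COC(=O)/C(CO[Si](C)(C)C(C)(C)C)=C(\O[Si](CC)(CC)CC)COc1c(Br)c(C)cc2OC(C)(C)OCc12 | intermediate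
17 | lithium dienolate of 16 | COC(O[Li])=C(CO[Si](C)(C)C(C)(C)C)C(O[Si](CC)(CC)CC)=COc1c(Br)c(C)cc2OC(C)(C)OCc12 | intermediate
18 | 5-(benzyloxy)butenolide carrying the donor chain at C-4 (isomer mixture) | COC(=O)C(CO[Si](C)(C)C(C)(C)C)=C(O[Si](CC)(CC)CC)C(Oc1c(Br)c(C)cc2OC(C)(C)OCc12)C1=CC(=O)OC1OCc1ccccc1 | intermediate
19 | 4-(aryloxy)-3-(benzyloxy)-6-{[(tert-butyldimethylsilyl)oxy]methyl}-7-hydroxy-5-[(triethylsilyl)oxy]isobenzofuran-1(3H)-one (racemic) | CC1(C)OCc2c(Oc3c(O[Si](CC)(CC)CC)c(CO[Si](C)(C)C(C)(C)C)c(O)c4c3C(OCc5ccccc5)OC4=O)c(Br)c(C)cc2O1 | intermediate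
20 | 4-(aryloxy)-3-(benzyloxy)-6-{[(tert-butyldimethylsilyl)oxy]methyl}-5,7-dihydroxyisobenzofuran-1(3H)-one (racemic) | CC1(C)OCc2c(Oc3c(O)c(CO[Si](C)(C)C(C)(C)C)c(O)c4c3C(OCc5ccccc5)OC4=O)c(Br)c(C)cc2O1 | intermediate
21 | depsidone: benzyl acetal, ring-A acetonide, ring-B CH2OTBS, free ring-B phenol (racemic) | Cc1cc2OC(C)(C)OCc2c2c1C(=O)Oc1c(CO[Si](C)(C)C(C)(C)C)c(O)c3c(c1O2)C(OCc1ccccc1)OC3=O | intermediate
22 | depsidone 21 with the ring-B phenol as TBS ether (racemic) | Cc1cc2OC(C)(C)OCc2c2c1C(=O)Oc1c(CO[Si](C)(C)C(C)(C)C)c(O[Si](C)(C)C(C)(C)C)c3c(c1O2)C(OCc1ccccc1)OC3=O | intermediate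
23 | protected depsidone lactol (racemic) | Cc1cc2OC(C)(C)OCc2c2c1C(=O)Oc1c(CO[Si](C)(C)C(C)(C)C)c(O[Si](C)(C)C(C)(C)C)c3c(c1O2)C(O)OC3=O | intermediate
24 | protected depsidone (S)-lactol isobutyrate | Cc1cc2OC(C)(C)OCc2c2c1C(=O)Oc1c(CO[Si](C)(C)C(C)(C)C)c(O[Si](C)(C)C(C)(C)C)c3c(c1O2)[C@@H](OC(=O)C(C)C)OC3=O | intermediate
25 | deprotected depsidone (S)-lactol isobutyrate | Cc1cc(O)c(CO)c2c1C(=O)Oc1c(CO)c(O)c3c(c1O2)[C@@H](OC(=O)C(C)C)OC3=O | intermediate
26 | target depsidone, (S)-lactol (CNP0155661.1) | Cc1cc(O)c(CO)c2c1C(=O)Oc1c(CO)c(O)c3c(c1O2)[C@@H](O)OC3=O | target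

**Step count**

Total: 17 steps. Longest linear sequence: 14 steps (steps 3–6 and 8–17, from atranol 4).

**Steps most likely to fail**

Step 10. The dienolate may be quenched by proton transfer from the acetal C–H of the butenolide, may lose silanolate by β-elimination before it adds, or the second-stage ring closure may stall. The fallback forms the same two bonds under neutral conditions by known Diels–Alder chemistry of alkoxy-bis(silyloxy)dienes with halogenated dienophiles. It sets out from 16: LDA and TMSCl in THF at −78 °C should give the 1-methoxy-1-(trimethylsilyloxy)-3-(triethylsilyloxy)diene F1. Heating F1 with butenolide 3 in toluene (80–110 °C) should give, in the normal-polarity sense (aryloxy-bearing diene terminus to the brominated β-carbon), the bicyclic bromo lactone cycloadduct F2. Triethylamine at rt should then eliminate HBr and methoxytrimethylsilane from F2, and the dienone tautomerises to the phenol. The fallback comes back to the route at 19.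

Step 12. Oxidative addition at the doubly ortho-substituted bromide and capture of the acylpalladium by the hindered phenol may both be slow, so that protodebromination or intermolecular ester formation takes over. The fallback separates carbonylation from ring closure. It sets out from 19, which still carries the triethylsilyl group: palladium-catalysed aryloxycarbonylation with 2,4,6-trichlorophenyl formate and Et3N (Pd(OAc)2, Xantphos, toluene, 80 °C; CO formed in situ) should give the ring-A 2,4,6-trichlorophenyl ester F3. CsF in DMF at 0 °C then removes the silyl group, and the phenoxide closes the seven-membered lactone by transesterification of the active ester. The fallback comes back at 21 and replaces steps 11 and 12.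

Step 17. The lipase may not accept the crowded acylal, and a slow reaction gives the released lactol time to epimerise by ring opening. The fallback replaces the enzyme by a chemical, neutral release. It sets out from 23: the same isothiourea-catalysed dynamic kinetic resolution, run with 4-azidobutanoic anhydride, should give the protected (S)-lactol 4-azidobutanoate F4. Aqueous HF in MeCN should then give the deprotected (S)-lactol 4-azidobutanoate F5. PMe3 in THF/H2O at 0 °C (Staudinger reduction) gives an amine that lactamises to pyrrolidin-2-one and frees the lactol oxygen without touching the C–O bond at the stereocentre. The fallback comes back at 26.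

**Further compounds**

F1 | step 10 | 4-(aryloxy)-1-methoxy-2-{[(tert-butyldimethylsilyl)oxy]methyl}-3-(triethylsilyloxy)-1-(trimethylsilyloxy)buta-1,3-diene | COC(O[Si](C)(C)C)=C(CO[Si](C)(C)C(C)(C)C)C(O[Si](CC)(CC)CC)=COc1c(Br)c(C)cc2OC(C)(C)OCc12
F2 | step 10 | Diels–Alder adduct of F1 and 3 (bromine at the ring fusion, mixed methyl trimethylsilyl ketal; isomer mixture) | COC1(O[Si](C)(C)C)C(CO[Si](C)(C)C(C)(C)C)=C(O[Si](CC)(CC)CC)C(Oc2c(Br)c(C)cc3OC(C)(C)OCc23)C2(Br)C(OCc3ccccc3)OC(=O)C12
F3 | step 12 | 2,4,6-trichlorophenyl ester at the ring-A carbon of 19 that bore bromine (racemic) | CC1(C)OCc2c(Oc3c(O[Si](CC)(CC)CC)c(CO[Si](C)(C)C(C)(C)C)c(O)c4c3C(OCc5ccccc5)OC4=O)c(C(=O)Oc3c(Cl)cc(Cl)cc3Cl)c(C)cc2O1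
F4 | step 17 | protected depsidone (S)-lactol 4-azidobutanoate | Cc1cc2OC(C)(C)OCc2c2c1C(=O)Oc1c(CO[Si](C)(C)C(C)(C)C)c(O[Si](C)(C)C(C)(C)C)c3c(c1O2)[C@@H](OC(=O)CCCN=[N+]=[N-])OC3=O
F5 | step 17 | deprotected depsidone (S)-lactol 4-azidobutanoate | Cc1cc(O)c(CO)c2c1C(=O)Oc1c(CO)c(O)c3c(c1O2)[C@@H](OC(=O)CCCN=[N+]=[N-])OC3=O
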